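The disconnection opens ring A of the upper unit, a phloroglucinol joined to upper C4 through C4a, at its C4a–C5 bond: its six carbons (C4a, C8a, C8, C7, C6, C5) then form a methyl 3,5-dioxo ester chain on upper C4. One Claisen cyclisation closes and aromatises this ring, so the 4β→8 bond between the units exists before the upper flavan does. The precursor carries the benzylated 4β-allyl lower unit (bonded at C8) on upper C4, the upper C3 and C2 oxygens as erythro TBS and TES ethers, and the chain grown from a cis γ-lactone. The two equivalent ortho-hydroxyls of ring A later close ring C at C2 with inversion.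

Key step: step 13

Remark (names): "upper" and "lower" are the two flavan units with flavan numbering; 4β means trans to the 3-oxygen; Ar8 = (2R,3R,4S)-4-allyl-3,5,7-tris(benzyloxy)-2-[3,4-bis(benzyloxy)phenyl]chroman-8-yl; ArB = 3,4-bis(benzyloxy)phenyl.
Remark (assumption): the sense of induction of the cinchona salt in step 7 is taken by analogy with unsubstituted 2-silyloxyfurans; if it proves opposite, the quinidine-derived pseudoenantiomer is used instead.

Step 1
Reactants: 1 (−)-epicatechin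
Product: 2 5,7,3',4'-tetra-O-benzylepicatechin
Conditions: BnBr (4.4 equiv), K2CO3, DMF, 0 °C → rt
Reagents that add atoms: benzyl bromide, BrCc1ccccc1
Why: Williamson etherification under weak base benzylates only the four phenols (the 3-hydroxyl is not deprotonated) and leaves C2 and C3 untouched.

Step 2
Reactants: 2 5,7,3',4'-tetra-O-benzylepicatechin
Product: 3 4β-(2-ethoxyethoxy) ether of 2
Conditions: DDQ (2 equiv), EtOCH2CH2OH, CH2Cl2, rt
Reagents that add atoms: 2-ethoxyethanol, CCOCCO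
Why: Oxidative benzylic etherification: DDQ removes hydride from C4 and the cation stabilised by the 5,7-dibenzyloxy ring A is captured by the alcohol on the face opposite the 3-hydroxyl, which sets C4 as 4β (3,4-trans).

Step 3
Reactants: 3 4β-(2-ethoxyethoxy) ether
Product: 4 3-O-benzyl ether of 3
Conditions: NaH, BnBr, Bu4NI (cat.), DMF, 0 °C → rt
Reagents that add atoms: benzyl bromide, BrCc1ccccc1
Why: Williamson etherification of the secondary alkoxide; the C4 ether is stable to base, so no stereocentre is touched.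

Step 4
Reactants: 4 penta-O-benzyl 4β-ether
Product: 5 8-bromide of 4
Conditions: NBS (1.0 equiv), CH2Cl2, −78 → 0 °C
Reagents that add atoms: N-bromosuccinimide, O=C1CCC(=O)N1Br
Why: Electrophilic aromatic bromination goes to C8, the more reactive of the two free positions of a 5,7-dialkoxyflavan ring A; the bromine marks the later coupling site and blocks self-condensation through C8 in step 5.

Step 5
Reactants: 5 8-bromo 4β-ether
Product: 6 4β-allyl 8-bromide
Conditions: allylSiMe3 (5 equiv), TMSOTf (0.2 equiv), CH2Cl2, −78 → −40 °C; aq. NaHCO3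
Reagents that add atoms: allyltrimethylsilane, C=CC[Si](C)(C)C
Why: Hosomi–Sakurai allylation: TMSOTf ionises the C4 ether to the ring-A-stabilised cation and the allylsilane adds anti to the 3-benzyloxy group, which gives the 4β-allyl (3,4-trans) compound.

Step 6
Reactants: 7 4-bromofuran-2(5H)-one
Product: 8 4-bromo-2-(trimethylsilyloxy)furan
Conditions: TMSOTf, Et3N, Et2O, 0 °C; pentane, filtration
Reagents that add atoms: trimethylsilyl triflate, C[Si](C)(C)OS(=O)(=O)C(F)(F)F
Why: Soft enolisation with O-silylation turns the butenolide into the aromatic 2-silyloxyfuran, a dienolate equivalent that is nucleophilic at C5.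

Step 7
Reactants: 8 4-bromo-2-(trimethylsilyloxy)furan; 9 3,4-bis(benzyloxy)benzaldehyde
Product: 10 anti aldol adduct (bromobutenolide alcohol)
Conditions: 1-[3,5-bis(trifluoromethyl)phenyl]-3-(9-deoxy-epi-quinin-9-yl)thiourea·CF3CO2H (10 mol %), CH2Cl2, −30 °C; then aq. citric acid, THF, 0 °C
Reagents that add atoms: none
Why: Vinylogous Mukaiyama aldol addition under anionic activation: the carboxylate takes silicon, the chiral ammonium dienolate adds through C5 to the thiourea-bound aldehyde, the open ion-pair transition state should favour the anti (erythro) adduct as fluoride-triggered additions of silyloxyfurans do, and the cinchona scaffold selects the face (new centres upper C3 and upper C2, catalyst control).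

Step 8
Reactants: 10 anti aldol adduct
Product: 11 triethylsilyl ether of 10
Conditions: TESOTf, 2,6-lutidine, CH2Cl2, −78 °C
Reagents that add atoms: triethylsilyl triflate, CC[Si](CC)(CC)OS(=O)(=O)C(F)(F)F
Why: O-silylation at low temperature avoids retro-aldol and elimination; TES is placed on this oxygen (upper C2) because it must later be freed beside a TBS ether.

Step 9
Reactants: 6 4β-allyl 8-bromide; 11 silylated bromobutenolide
Product: 14 C8-coupled butenolide, via aryllithium 12 (not isolated), via arylzinc chloride 13 (not isolated)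
Conditions: 6, t-BuLi (2 equiv), THF, −78 °C; ZnCl2, −78 °C → rt; 11, Pd2(dba)3 (2.5 mol %), SPhos (10 mol %), THF, 50 °C
Reagents that add atoms: none
Why: Bromine–lithium exchange, transmetalation to zinc and Negishi coupling join lower C8 to C4 of the butenolide; the arylzinc tolerates the lactone and its C5–H, SPhos serves the di-ortho-substituted partner, and any stereoisomer carried by 11 is now a separable diastereomer.

Step 10
Reactants: 14 C8-coupled butenolide
Product: 15 cis-4,5-disubstituted γ-lactone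
Conditions: Cu(OAc)2·H2O (5 mol %), 1,2-bis(diphenylphosphino)benzene (5 mol %), (EtO)2MeSiH, t-BuOH, toluene, rt
Reagents that add atoms: none
Why: Conjugate reduction by bisphosphine-ligated CuH, chosen for a hindered β-carbon: hydride adds to C4 on the face away from the C5 side chain, so Ar8 ends cis to that chain (upper C4, substrate control), and the copper enolate is protonated by t-BuOH; the isolated alkene and the benzyl ethers do not react with CuH.

Step 11
Reactants: 15 cis-lactone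
Product: 17 C3-silylated Weinreb amide, via hydroxy Weinreb amide 16 (not isolated)
Conditions: MeNHOMe·HCl, AlMe3, CH2Cl2, 0 °C → rt; aq. potassium sodium tartrate; crude 16, TBSOTf, 2,6-lutidine, CH2Cl2, −78 → 0 °C
Reagents that add atoms: N,O-dimethylhydroxylamine hydrochloride, CNOC.Cl; tert-butyldimethylsilyl triflate, CC(C)(C)[Si](C)(C)OS(=O)(=O)C(F)(F)F
Why: Weinreb aminolysis opens the lactone and the liberated upper C3 hydroxyl is silylated at once, before it can relactonise and before any ketone exists with which it could form a hemiketal; no stereocentre is involved.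

Step 12
Reactants: 17 C3-silylated Weinreb amide; 18 methyl acetoacetate
Product: 20 methyl 3,5-dioxo ester (precursor of the key step), via dilithium dianion 19 (not isolated)
Conditions: 18 (3 equiv), LiN(i-Pr)2 (6 equiv), THF, 0 °C; 17, −78 → −20 °C; AcOH
Reagents that add atoms: none
Why: Acylation of the acetoacetate dianion at its terminal carbon by the Weinreb amide (stable chelate, no second addition) extends the chain to the 3,5-dioxo ester; the stereocentres lie β or further from every carbonyl and are not at risk.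

Step 13
Reactants: 20 methyl 3,5-dioxo ester
Product: 22 upper ring A phloroglucinol (C2–OTES, C3–OTBS), via cyclohexane-1,3,5-trione 21 (not isolated)
Conditions: Mg(OMe)2 (10 equiv), MeOH/toluene 1:1, 70 °C; then AcOH, 0 °C
Reagents that add atoms: none
Why: Mg(OMe)2 converts the dioxo ester into magnesium-chelated enolates that exchange protons reversibly in methanol, so the enolate of the C8a ketone toward the C4a methylene is reached while the ester carbonyl (C5) is still free; C4a adds to C5, methoxide leaves, and trione 21 tautomerises to the phloroglucinol, whose formation as an aromatic magnesium phenoxide makes the sequence irreversible. The closest known reaction type is the base-induced Claisen (Dieckmann-type) cyclisation of 3,5-dioxoalkanoates to phloroglucinols and of δ-keto esters to cyclohexane-1,3-diones, the laboratory counterpart of C6-to-C1 polyketide folding. Ring A closes 6-exo-trig at the ester carbonyl, forming the C4a–C5 bond. No stereocentre is created, and upper C4, C3 and C2 are not enolisable (C4 is β to the ketone and neither silyloxy group is β to it), so their configurations are carried through. The selectivity needed is C-acylation by C4a instead of O-acylation to a 4-hydroxy-2-pyranone or methanolytic cleavage of the chain: carbanions at C8 or C6 could only close four-membered rings, the pyranone is reopened by methoxide whereas the aromatic ring is a thermodynamic sink, and chelation by magnesium shields the 1,3-dicarbonyl units. Both hydroxyls stay silylated so that neither can add to the C8a ketone before the ring forms.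

Step 14
Reactants: 22 upper ring A phloroglucinol
Product: 23 upper C2 alcohol
Conditions: HF·pyridine, pyridine, THF, 0 °C
Reagents that add atoms: none
Why: Selective fluoride cleavage of the secondary TES ether beside the more hindered and more robust TBS ether frees only the upper C2 hydroxyl; material that lost TES under the methoxide of step 13 is the same compound.

Step 15
Reactants: 23 upper C2 alcohol
Product: 24 dimer with ring C closed (upper 5,7-diol, 3-O-TBS)
Conditions: PPh3, DIAD, THF (0.01 M), 0 °C → rt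
Reagents that add atoms: none
Why: Intramolecular Mitsunobu etherification: a ring A phenol protonates the betaine, the C2 hydroxyl is activated on phosphorus and displaced by the ortho-phenoxide (6-exo-tet) with inversion, which turns the erythro 2,3-pattern into the 2,3-cis ring C; the two ortho-hydroxyls are equivalent, the para-hydroxyl cannot reach, and the C3 silyl ether excludes five-membered closure.

Step 16
Reactants: 24 dimer with upper 5,7-diol
Product: 25 fully benzylated 3-O-TBS dimer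
Conditions: BnBr, K2CO3, DMF, rt
Reagents that add atoms: benzyl bromide, BrCc1ccccc1
Why: Williamson benzylation of the two remaining phenols (upper C5–OH and C7–OH) shields the electron-rich ring from the oxidants of steps 18 and 19 and adds only groups that the last step removes.

Step 17
Reactants: 25 fully benzylated 3-O-TBS dimer
Product: 26 nona-O-benzyl 4β-allyl dimer with free upper 3-OH
Conditions: HF·pyridine (excess), THF, rt → 40 °C
Reagents that add atoms: none
Why: Fluoride desilylation of the hindered 3-O-TBS ether; nothing else in 25 is fluoride-labile.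

Step 18
Reactants: 26 nona-O-benzyl 4β-allyl dimer
Product: 28 aldehyde, via diol 27 (not isolated)
Conditions: OsO4 (2 mol %), NMO, THF/acetone/H2O, rt; then NaIO4, rt
Reagents that add atoms: N-methylmorpholine N-oxide, C[N+]1([O-])CCOCC1; osmium tetroxide, O=[Os](=O)(=O)=O; water, O
Why: Lemieux–Johnson cleavage: OsO4 dihydroxylates the only alkene and periodate cleaves diol 27 to the aldehyde with loss of formaldehyde; with every phenol benzylated the arenes resist both oxidants.

Step 19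
Reactants: 28 aldehyde
Product: 29 nona-O-benzyl acid
Conditions: NaClO2, NaH2PO4, 2-methyl-2-butene, t-BuOH/THF/H2O, 0 °C → rt
Reagents that add atoms: sodium chlorite, [Na+].[O-]Cl=O
Why: Pinnick oxidation converts the aldehyde into the acid under buffered conditions; 2-methyl-2-butene traps HOCl before it can chlorinate the alkoxyarenes, and there is no α-stereocentre.

Step 20
Reactants: 29 nona-O-benzyl acid
Product: 30 epicatechin-(4β→8)-4β-(carboxymethyl)epicatechin (target)
Conditions: H2 (1 atm), Pd(OH)2/C, THF/MeOH/H2O, rt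
Reagents that add atoms: none
Why: Hydrogenolysis removes all nine benzyl ethers under neutral conditions, as is usual for benzylated procyanidins; the pyran C–O bonds, the C4–C8 bond and the acid remain.

Compound list

1 | (−)-epicatechin, (2R,3R)-2-(3,4-dihydroxyphenyl)chromane-3,5,7-triol | C1c2c(O)cc(O)cc2O[C@H](c2ccc(O)c(O)c2)[C@@H]1O | starting material
2 | (2R,3R)-5,7-bis(benzyloxy)-2-ArB-chroman-3-ol (5,7,3',4'-tetra-O-benzylepicatechin) | C1c2c(OCc5ccccc5)cc(OCc5ccccc5)cc2O[C@H](c2ccc(OCc5ccccc5)c(OCc5ccccc5)c2)[C@@H]1O | intermediate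
3 | (2R,3R,4S)-5,7-bis(benzyloxy)-2-ArB-4-(2-ethoxyethoxy)chroman-3-ol (4β-ether) | CCOCCO[C@H]1c2c(OCc5ccccc5)cc(OCc5ccccc5)cc2O[C@H](c2ccc(OCc5ccccc5)c(OCc5ccccc5)c2)[C@@H]1O | intermediate
4 | (2R,3R,4S)-3,5,7-tris(benzyloxy)-2-ArB-4-(2-ethoxyethoxy)chromane | CCOCCO[C@H]1c2c(OCc5ccccc5)cc(OCc5ccccc5)cc2O[C@H](c2ccc(OCc5ccccc5)c(OCc5ccccc5)c2)[C@@H]1OCc5ccccc5 | intermediate
5 | (2R,3R,4S)-3,5,7-tris(benzyloxy)-2-ArB-8-bromo-4-(2-ethoxyethoxy)chromane | CCOCCO[C@H]1c2c(OCc5ccccc5)cc(OCc5ccccc5)c(Br)c2O[C@H](c2ccc(OCc5ccccc5)c(OCc5ccccc5)c2)[C@@H]1OCc5ccccc5 | intermediate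
6 | (2R,3R,4S)-4-allyl-3,5,7-tris(benzyloxy)-2-ArB-8-bromochromane (Ar8–Br) | C=CC[C@H]1c2c(OCc5ccccc5)cc(OCc5ccccc5)c(Br)c2O[C@H](c2ccc(OCc5ccccc5)c(OCc5ccccc5)c2)[C@@H]1OCc5ccccc5 | intermediate
7 | 4-bromofuran-2(5H)-one | O=C1C=C(Br)CO1 | starting material
8 | 4-bromo-2-(trimethylsilyloxy)furan | C[Si](C)(C)Oc1cc(Br)co1 | intermediate
9 | 3,4-bis(benzyloxy)benzaldehyde | O=Cc1ccc(OCc2ccccc2)c(OCc2ccccc2)c1 | starting material
10 | (5S)-5-[(S)-ArB(hydroxy)methyl]-4-bromofuran-2(5H)-one (anti, erythro) | O=C1C=C(Br)[C@H]([C@@H](O)c2ccc(OCc5ccccc5)c(OCc5ccccc5)c2)O1 | intermediate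
11 | (5S)-5-[(S)-ArB(triethylsilyloxy)methyl]-4-bromofuran-2(5H)-one | O=C1C=C(Br)[C@H]([C@@H](O[Si](CC)(CC)CC)c2ccc(OCc5ccccc5)c(OCc5ccccc5)c2)O1 | intermediate
12 | Ar8–Li, the 8-lithio derivative of 6 | C=CC[C@H]1c2c(OCc5ccccc5)cc(OCc5ccccc5)c([Li])c2O[C@H](c2ccc(OCc5ccccc5)c(OCc5ccccc5)c2)[C@@H]1OCc5ccccc5 | intermediate (not isolated)
13 | Ar8–ZnCl, the 8-chlorozincio derivative of 6 | C=CC[C@H]1c2c(OCc5ccccc5)cc(OCc5ccccc5)c([Zn]Cl)c2O[C@H](c2ccc(OCc5ccccc5)c(OCc5ccccc5)c2)[C@@H]1OCc5ccccc5 | intermediate (not isolated)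
14 | (5R)-4-Ar8-5-[(S)-ArB(triethylsilyloxy)methyl]furan-2(5H)-one | C=CC[C@H]1c2c(OCc5ccccc5)cc(OCc5ccccc5)c(C3=CC(=O)O[C@H]3[C@@H](O[Si](CC)(CC)CC)c4ccc(OCc5ccccc5)c(OCc5ccccc5)c4)c2O[C@H](c2ccc(OCc5ccccc5)c(OCc5ccccc5)c2)[C@@H]1OCc5ccccc5 | intermediate
15 | (4R,5R)-4-Ar8-5-[(S)-ArB(triethylsilyloxy)methyl]dihydrofuran-2(3H)-one (4,5-cis) | C=CC[C@H]1c2c(OCc5ccccc5)cc(OCc5ccccc5)c([C@H]3CC(=O)O[C@H]3[C@@H](O[Si](CC)(CC)CC)c4ccc(OCc5ccccc5)c(OCc5ccccc5)c4)c2O[C@H](c2ccc(OCc5ccccc5)c(OCc5ccccc5)c2)[C@@H]1OCc5ccccc5 | intermediate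
16 | (3R,4R,5S)-3-Ar8-5-ArB-4-hydroxy-N-methoxy-N-methyl-5-(triethylsilyloxy)pentanamide | C=CC[C@H]1c2c(OCc5ccccc5)cc(OCc5ccccc5)c([C@@H](CC(=O)N(C)OC)[C@@H](O)[C@@H](O[Si](CC)(CC)CC)c4ccc(OCc5ccccc5)c(OCc5ccccc5)c4)c2O[C@H](c2ccc(OCc5ccccc5)c(OCc5ccccc5)c2)[C@@H]1OCc5ccccc5 | intermediate (not isolated)
17 | (3R,4R,5S)-3-Ar8-5-ArB-4-(tert-butyldimethylsilyloxy)-N-methoxy-N-methyl-5-(triethylsilyloxy)pentanamide | C=CC[C@H]1c2c(OCc5ccccc5)cc(OCc5ccccc5)c([C@@H](CC(=O)N(C)OC)[C@@H](O[Si](C)(C)C(C)(C)C)[C@@H](O[Si](CC)(CC)CC)c4ccc(OCc5ccccc5)c(OCc5ccccc5)c4)c2O[C@H](c2ccc(OCc5ccccc5)c(OCc5ccccc5)c2)[C@@H]1OCc5ccccc5 | intermediate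
18 | methyl acetoacetate | COC(=O)CC(C)=O | starting material
19 | dilithium dianion of methyl acetoacetate | [Li+].[Li+].[CH2-]C(=O)[CH-]C(=O)OC | intermediate (not isolated)
20 | methyl (7R,8R,9S)-7-Ar8-9-ArB-8-(tert-butyldimethylsilyloxy)-3,5-dioxo-9-(triethylsilyloxy)nonanoate (chain C7, C8, C9 = upper C4, C3, C2; chain C6 = upper C4a) | C=CC[C@H]1c2c(OCc5ccccc5)cc(OCc5ccccc5)c([C@@H](CC(=O)CC(=O)CC(=O)OC)[C@@H](O[Si](C)(C)C(C)(C)C)[C@@H](O[Si](CC)(CC)CC)c4ccc(OCc5ccccc5)c(OCc5ccccc5)c4)c2O[C@H](c2ccc(OCc5ccccc5)c(OCc5ccccc5)c2)[C@@H]1OCc5ccccc5 | intermediate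
21 | 2-[(1R,2R,3S)-1-Ar8-3-ArB-2-(tert-butyldimethylsilyloxy)-3-(triethylsilyloxy)propyl]cyclohexane-1,3,5-trione | C=CC[C@H]1c2c(OCc5ccccc5)cc(OCc5ccccc5)c([C@@H](C4C(=O)CC(=O)CC4=O)[C@@H](O[Si](C)(C)C(C)(C)C)[C@@H](O[Si](CC)(CC)CC)c4ccc(OCc5ccccc5)c(OCc5ccccc5)c4)c2O[C@H](c2ccc(OCc5ccccc5)c(OCc5ccccc5)c2)[C@@H]1OCc5ccccc5 | intermediate (not isolated)
22 | 2-[(1R,2R,3S)-1-Ar8-3-ArB-2-(tert-butyldimethylsilyloxy)-3-(triethylsilyloxy)propyl]benzene-1,3,5-triol | C=CC[C@H]1c2c(OCc5ccccc5)cc(OCc5ccccc5)c([C@@H](c4c(O)cc(O)cc4O)[C@@H](O[Si](C)(C)C(C)(C)C)[C@@H](O[Si](CC)(CC)CC)c4ccc(OCc5ccccc5)c(OCc5ccccc5)c4)c2O[C@H](c2ccc(OCc5ccccc5)c(OCc5ccccc5)c2)[C@@H]1OCc5ccccc5 | intermediate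
23 | 2-[(1R,2R,3S)-1-Ar8-3-ArB-2-(tert-butyldimethylsilyloxy)-3-hydroxypropyl]benzene-1,3,5-triol | C=CC[C@H]1c2c(OCc5ccccc5)cc(OCc5ccccc5)c([C@@H](c4c(O)cc(O)cc4O)[C@@H](O[Si](C)(C)C(C)(C)C)[C@@H](O)c4ccc(OCc5ccccc5)c(OCc5ccccc5)c4)c2O[C@H](c2ccc(OCc5ccccc5)c(OCc5ccccc5)c2)[C@@H]1OCc5ccccc5 | intermediate
24 | 3-O-(tert-butyldimethylsilyl)-3',4'-di-O-benzylepicatechin-(4β→8)-4β-allyl-3,5,7,3',4'-penta-O-benzylepicatechin | C=CC[C@H]1c2c(OCc5ccccc5)cc(OCc5ccccc5)c([C@H]3c4c(O)cc(O)cc4O[C@H](c4ccc(OCc5ccccc5)c(OCc5ccccc5)c4)[C@@H]3O[Si](C)(C)C(C)(C)C)c2O[C@H](c2ccc(OCc5ccccc5)c(OCc5ccccc5)c2)[C@@H]1OCc5ccccc5 | intermediate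
25 | 3-O-(tert-butyldimethylsilyl)-5,7,3',4'-tetra-O-benzylepicatechin-(4β→8)-4β-allyl-3,5,7,3',4'-penta-O-benzylepicatechin | C=CC[C@H]1c2c(OCc5ccccc5)cc(OCc5ccccc5)c([C@H]3c4c(OCc5ccccc5)cc(OCc5ccccc5)cc4O[C@H](c4ccc(OCc5ccccc5)c(OCc5ccccc5)c4)[C@@H]3O[Si](C)(C)C(C)(C)C)c2O[C@H](c2ccc(OCc5ccccc5)c(OCc5ccccc5)c2)[C@@H]1OCc5ccccc5 | intermediate
26 | 5,7,3',4'-tetra-O-benzylepicatechin-(4β→8)-4β-allyl-3,5,7,3',4'-penta-O-benzylepicatechin | C=CC[C@H]1c2c(OCc5ccccc5)cc(OCc5ccccc5)c([C@H]3c4c(OCc5ccccc5)cc(OCc5ccccc5)cc4O[C@H](c4ccc(OCc5ccccc5)c(OCc5ccccc5)c4)[C@@H]3O)c2O[C@H](c2ccc(OCc5ccccc5)c(OCc5ccccc5)c2)[C@@H]1OCc5ccccc5 | intermediate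
27 | 4β-(2,3-dihydroxypropyl) analogue of 26 (both epimers at the new carbinol) | OCC(O)C[C@H]1c2c(OCc5ccccc5)cc(OCc5ccccc5)c([C@H]3c4c(OCc5ccccc5)cc(OCc5ccccc5)cc4O[C@H](c4ccc(OCc5ccccc5)c(OCc5ccccc5)c4)[C@@H]3O)c2O[C@H](c2ccc(OCc5ccccc5)c(OCc5ccccc5)c2)[C@@H]1OCc5ccccc5 | intermediate (not isolated)
28 | 4β-(2-oxoethyl) analogue of 26 | O=CC[C@H]1c2c(OCc5ccccc5)cc(OCc5ccccc5)c([C@H]3c4c(OCc5ccccc5)cc(OCc5ccccc5)cc4O[C@H](c4ccc(OCc5ccccc5)c(OCc5ccccc5)c4)[C@@H]3O)c2O[C@H](c2ccc(OCc5ccccc5)c(OCc5ccccc5)c2)[C@@H]1OCc5ccccc5 | intermediate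
29 | 5,7,3',4'-tetra-O-benzylepicatechin-(4β→8)-4β-(carboxymethyl)-3,5,7,3',4'-penta-O-benzylepicatechin | O=C(O)C[C@H]1c2c(OCc5ccccc5)cc(OCc5ccccc5)c([C@H]3c4c(OCc5ccccc5)cc(OCc5ccccc5)cc4O[C@H](c4ccc(OCc5ccccc5)c(OCc5ccccc5)c4)[C@@H]3O)c2O[C@H](c2ccc(OCc5ccccc5)c(OCc5ccccc5)c2)[C@@H]1OCc5ccccc5 | intermediate
30 | epicatechin-(4β→8)-4β-(carboxymethyl)epicatechin, CNP0190976.1 | O=C(O)C[C@H]1c2c(O)cc(O)c([C@H]3c4c(O)cc(O)cc4O[C@H](c4ccc(O)c(O)c4)[C@@H]3O)c2O[C@H](c2ccc(O)c(O)c2)[C@@H]1O | target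

Total step count: 20. Longest linear sequence: 17 steps (steps 1–5 and 9–20, from epicatechin); steps 6–8 form the three-step side branch.

The three steps most likely to fail

Step 13. The enolate at the C4a methylene may form too slowly beside the far more acidic C8 and C6 methylenes, so that O-acylation to the pyranone and methanolytic cleavage of the chain outrun ring closure. The fallback gives up building ring A and joins two complete flavan units by the established acid-promoted 4β→8 coupling. It sets out from 6 and 3: bromine–lithium exchange on 6 and protonation (t-BuLi, THF, −78 °C; MeOH) should give (2R,3R,4S)-4-allyl-3,5,7-tris(benzyloxy)-2-ArB-chromane F1. F1 (3 equiv, to suppress self-condensation of 3) and 3 with TMSOTf (cat.) in CH2Cl2 at −78 °C should then give 26 directly, because C8 of F1 attacks the C4 cation of 3 anti to its free 3-hydroxyl. The route is rejoined at 26.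

Step 15. Ionisation of the activated benzylic C2–O bond, whose cation is stabilised by the 3,4-dibenzyloxyphenyl group, would erode the inversion and favour closure to the 2,3-trans ring; the crowded C2 may also resist displacement. The fallback closes ring C through a cyclic acyloxonium ion, in which the neighbouring oxygen holds the C2–O bond until backside attack. It sets out from 23: HF·pyridine (excess) should give the 2,3-diol 2-[(1R,2R,3S)-1-Ar8-3-ArB-2,3-dihydroxypropyl]benzene-1,3,5-triol F2; HC(OEt)3 with PPTS in CH2Cl2 its cyclic 2-ethoxy-1,3-dioxolane (orthoformate) F3; PPTS in 1,2-dichloroethane at 60 °C opens the derived dioxolan-2-ylium ion at C2 by the ortho-phenol with inversion to give the flavan 3-O-formate F4; K2CO3 in MeOH gives the 3-ol 3',4'-di-O-benzylepicatechin-(4β→8)-4β-allyl-3,5,7,3',4'-penta-O-benzylepicatechin F5; BnBr and K2CO3 in DMF benzylate its two phenols. The route is rejoined at 26.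

Step 7. Facial discrimination or the anti preference may be weak with the bromine-bearing dienolate and the electron-rich aldehyde, or the addition may stall. The fallback builds the two centres after the cross-coupling, where every stereoisomer is a diastereomer that chromatography can remove. It sets out from 6, 7 and 9: arylzinc 13 (made from 6 as in step 9) and 7 with Pd(PPh3)4 in THF at 50 °C should give 4-Ar8-furan-2(5H)-one F6; TESOTf and Et3N its silyloxyfuran 4-Ar8-2-(triethylsilyloxy)furan F7; F7 and 9 with Bu4NF (10 mol %) in THF at −78 °C should give the anti (erythro) adducts as their TES ethers, silyl transfer to the aldolate turning the fluoride over. Compound 14 is separated from the anti isomer of opposite configuration at both new centres and from syn isomers. The route is rejoined at 14.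

Further compounds

F1 | step 13 | (2R,3R,4S)-4-allyl-3,5,7-tris(benzyloxy)-2-ArB-chromane | C=CC[C@H]1c2c(OCc5ccccc5)cc(OCc5ccccc5)cc2O[C@H](c2ccc(OCc5ccccc5)c(OCc5ccccc5)c2)[C@@H]1OCc5ccccc5
F2 | step 15 | 2-[(1R,2R,3S)-1-Ar8-3-ArB-2,3-dihydroxypropyl]benzene-1,3,5-triol | C=CC[C@H]1c2c(OCc5ccccc5)cc(OCc5ccccc5)c([C@@H](c4c(O)cc(O)cc4O)[C@@H](O)[C@@H](O)c4ccc(OCc5ccccc5)c(OCc5ccccc5)c4)c2O[C@H](c2ccc(OCc5ccccc5)c(OCc5ccccc5)c2)[C@@H]1OCc5ccccc5
F3 | step 15 | cyclic 2-ethoxy-1,3-dioxolane (orthoformate) of diol F2, cis-4,5-disubstituted, both epimers at the orthoester carbon | C=CC[C@H]1c2c(OCc5ccccc5)cc(OCc5ccccc5)c([C@@H](c4c(O)cc(O)cc4O)[C@H]6OC(OCC)O[C@H]6c4ccc(OCc5ccccc5)c(OCc5ccccc5)c4)c2O[C@H](c2ccc(OCc5ccccc5)c(OCc5ccccc5)c2)[C@@H]1OCc5ccccc5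
F4 | step 15 | 3-O-formyl-3',4'-di-O-benzylepicatechin-(4β→8)-4β-allyl-3,5,7,3',4'-penta-O-benzylepicatechin | C=CC[C@H]1c2c(OCc5ccccc5)cc(OCc5ccccc5)c([C@H]3c4c(O)cc(O)cc4O[C@H](c4ccc(OCc5ccccc5)c(OCc5ccccc5)c4)[C@@H]3OC=O)c2O[C@H](c2ccc(OCc5ccccc5)c(OCc5ccccc5)c2)[C@@H]1OCc5ccccc5
F5 | step 15 | 3',4'-di-O-benzylepicatechin-(4β→8)-4β-allyl-3,5,7,3',4'-penta-O-benzylepicatechin | C=CC[C@H]1c2c(OCc5ccccc5)cc(OCc5ccccc5)c([C@H]3c4c(O)cc(O)cc4O[C@H](c4ccc(OCc5ccccc5)c(OCc5ccccc5)c4)[C@@H]3O)c2O[C@H](c2ccc(OCc5ccccc5)c(OCc5ccccc5)c2)[C@@H]1OCc5ccccc5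
F6 | step 7 | 4-Ar8-furan-2(5H)-one | C=CC[C@H]1c2c(OCc5ccccc5)cc(OCc5ccccc5)c(C3=CC(=O)OC3)c2O[C@H](c2ccc(OCc5ccccc5)c(OCc5ccccc5)c2)[C@@H]1OCc5ccccc5
F7 | step 7 | 4-Ar8-2-(triethylsilyloxy)furan | C=CC[C@H]1c2c(OCc5ccccc5)cc(OCc5ccccc5)c(-c3coc(O[Si](CC)(CC)CC)c3)c2O[C@H](c2ccc(OCc5ccccc5)c(OCc5ccccc5)c2)[C@@H]1OCc5ccccc5
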